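The plan cuts the cyclohexene ring (C1–C6, carotenoid numbering) at C4–C5 and C1–C6. The gem-dimethyl carbon C1, C2, the oxygenated C3 and C4 are the carbon chain of mesityl oxide; C5 with its methyl, C6 and the exocyclic C7 are a crotonyl unit. A single Lewis-acid annulation of the silyl dienol ether of mesityl oxide with an N-crotonyl oxazolidinone closes the ring, fixes C6 and delivers every ring carbon, the three methyls and C7. C7 then becomes a tetrazolyl sulfone, C3/C4/C5 are adjusted to the allylic alcohol, and Julia–Kocienski olefination with the C20 unit crocetin dialdehyde forms C7=C8.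

Key step: step 3

Assumption: all-E crocetin dialdehyde 16 is taken as a purchasable C20 building block, and the target is read as the (3R,6R) isomer with the C3 hydroxyl and the C6 side chain trans on the ring.

Step 1
Reactants: 1 mesityl oxide (4-methylpent-3-en-2-one)
Product: 2 tert-butyl(dimethyl)[(4-methylpenta-1,3-dien-2-yl)oxy]silane
Conditions: LiN(i-Pr)2, THF, −78 °C; then TBSCl, DMPU, −78 °C → rt
Reagents that add atoms: tert-butyldimethylsilyl chloride, CC(C)(C)[Si](C)(C)Cl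
Why: Kinetic deprotonation of the enone at the α′-methyl group by the hindered amide base and O-silylation of the cross-conjugated lithium dienolate (silyl enol ether formation) should give the 2-silyloxydiene.

Step 2
Reactants: 3 (R)-4-benzyloxazolidin-2-one; 4 (E)-but-2-enoyl chloride (crotonyl chloride)
Product: 5 (R)-4-benzyl-3-[(E)-but-2-enoyl]oxazolidin-2-one
Conditions: n-BuLi, THF, −78 °C; then 4, −78 → 0 °C
Reagents that add atoms: none
Why: N-acylation of the lithiated oxazolidinone with the acid chloride is the standard entry to N-enoyl imides and leaves the E-alkene and the auxiliary stereocentre untouched.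

Step 3
Reactants: 2 tert-butyl(dimethyl)[(4-methylpenta-1,3-dien-2-yl)oxy]silane; 5 (R)-4-benzyl-3-[(E)-but-2-enoyl]oxazolidin-2-one
Product: 7 (R)-4-benzyl-3-{[(1S,6R)-2,2,6-trimethyl-4-oxocyclohexyl]carbonyl}oxazolidin-2-one, via silyl enol ether 6 (not isolated)
Conditions: Me2AlCl (1.5 equiv), CH2Cl2, −78 → −20 °C; then 1 M HCl, THF, 0 °C → rt
Reagents that add atoms: none
Why: Excess Me2AlCl forms the cationic chelate of both imide carbonyls with the enoyl group s-cis, and the CH2 terminus of the silyloxydiene (C4) adds to the β-carbon (C5) in a Mukaiyama–Michael step from the face opposite the benzyl group; the chelated (Z)-aluminium enolate then attacks the silyloxyallyl cation at the gem-dimethyl carbon C1 (6-endo-trig Michael closure, or the same two bonds in an asynchronous Diels–Alder transition state), and acid hydrolyses silyl enol ether 6 to ketone 7. The closest known reactions are the auxiliary-controlled Diels–Alder reaction of N-enoyl oxazolidinones under R2AlCl and the aluminium-Lewis-acid double Michael annulation of hindered 2-silyloxydienes with enones. C5 is set by benzyl shielding of the chelated s-cis imide, and C6 by closure on the enolate face away from the benzyl group, which places the C5 methyl and the C6 acyl group trans and requires the (R)-auxiliary for the (6R) target. The step needs para regiochemistry, secured by the 2-silyloxy group that makes the CH2 terminus the nucleophile, and ring closure faster than silyl transfer to the enolate, which the bulky tert-butyldimethylsilyl group and the intramolecular setting favour. Only C6 has to be right, since C5 becomes sp2 in step 8.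

Step 4
Reactants: 7 (R)-4-benzyl-3-{[(1S,6R)-2,2,6-trimethyl-4-oxocyclohexyl]carbonyl}oxazolidin-2-one
Product: 8 (R)-4-benzyl-3-{[(8S,9R)-7,7,9-trimethyl-1,4-dioxaspiro[4.5]decan-8-yl]carbonyl}oxazolidin-2-one
Conditions: HOCH2CH2OH, TsOH·H2O (cat.), benzene, reflux (Dean–Stark)
Reagents that add atoms: ethylene glycol, OCCO
Why: Acid-catalysed dioxolane formation with azeotropic removal of water masks the C3 ketone before hydride treatment, and the imide and both stereocentres are inert to these conditions.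

Step 5
Reactants: 8 (R)-4-benzyl-3-{[(8S,9R)-7,7,9-trimethyl-1,4-dioxaspiro[4.5]decan-8-yl]carbonyl}oxazolidin-2-one
Product: 9 [(8S,9R)-7,7,9-trimethyl-1,4-dioxaspiro[4.5]decan-8-yl]methanol
Conditions: LiBH4, MeOH (1 equiv), Et2O, 0 °C → rt
Reagents that add atoms: none
Why: Reductive cleavage of the auxiliary by LiBH4 at the exocyclic imide carbonyl should give the primary C7 alcohol without touching the ketal or epimerising C6, and the oxazolidinone is recovered.

Step 6
Reactants: 9 [(8S,9R)-7,7,9-trimethyl-1,4-dioxaspiro[4.5]decan-8-yl]methanol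
Product: 10 5-({[(8S,9R)-7,7,9-trimethyl-1,4-dioxaspiro[4.5]decan-8-yl]methyl}sulfanyl)-1-phenyl-1H-tetrazole
Conditions: 1-phenyl-1H-tetrazole-5-thiol, PPh3, DIAD, THF, 0 °C → rt
Reagents that add atoms: 1-phenyl-1H-tetrazole-5-thiol, Sc1nnnn1-c1ccccc1
Why: Mitsunobu thioetherification with the acidic tetrazole thiol displaces the activated primary oxygen by SN2 at the C7 methylene group, so no stereocentre is involved.

Step 7
Reactants: 10 5-({[(8S,9R)-7,7,9-trimethyl-1,4-dioxaspiro[4.5]decan-8-yl]methyl}sulfanyl)-1-phenyl-1H-tetrazole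
Product: 12 (4S,5R)-3,3,5-trimethyl-4-{[(1-phenyl-1H-tetrazol-5-yl)sulfonyl]methyl}cyclohexan-1-one, via sulfone ketal 11 (not isolated)
Conditions: (NH4)6Mo7O24·4H2O (cat.), 30% H2O2, EtOH, 0 °C → rt; Na2SO3 (aq); then 1 M HCl, THF, rt
Reagents that add atoms: hydrogen peroxide, OO; water, O
Why: The (NH4)6Mo7O24-catalysed peroxide oxidation takes the sulfide to the sulfone, and aqueous acid then hydrolyses the dioxolane to release the C3 ketone in the same flask.

Step 8
Reactants: 12 (4S,5R)-3,3,5-trimethyl-4-{[(1-phenyl-1H-tetrazol-5-yl)sulfonyl]methyl}cyclohexan-1-one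
Product: 13 (R)-3,5,5-trimethyl-4-{[(1-phenyl-1H-tetrazol-5-yl)sulfonyl]methyl}cyclohex-2-en-1-one
Conditions: IBX, 4-methoxypyridine N-oxide, DMSO, 25 °C
Reagents that add atoms: none
Why: IBX dehydrogenation runs through the enol, and because C1 is quaternary only the C4/C5 pair can lose two hydrogens, so the enone can form in one position only, while the mild N-oxide-assisted conditions should stop at the enone and leave the γ-hydrogen at C6 untouched.

Step 9
Reactants: 13 (R)-3,5,5-trimethyl-4-{[(1-phenyl-1H-tetrazol-5-yl)sulfonyl]methyl}cyclohex-2-en-1-one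
Product: 14 (1R,4R)-3,5,5-trimethyl-4-{[(1-phenyl-1H-tetrazol-5-yl)sulfonyl]methyl}cyclohex-2-en-1-ol
Conditions: (S)-1-methyl-3,3-diphenyltetrahydro-1H,3H-pyrrolo[1,2-c][1,3,2]oxazaborole [(S)-Me-CBS, 0.5 equiv], BH3·SMe2, THF, −30 °C; MeOH quench
Reagents that add atoms: none
Why: In this Corey–Bakshi–Shibata reduction the (S)-oxazaborolidine–borane complex treats the alkenyl side as the large group and should deliver hydride by reagent control to give the (3R) allylic alcohol, trans to the C6 substituent, under neutral conditions that avoid β-elimination of the sulfone.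

Step 10
Reactants: 14 (1R,4R)-3,5,5-trimethyl-4-{[(1-phenyl-1H-tetrazol-5-yl)sulfonyl]methyl}cyclohex-2-en-1-ol
Product: 15 5-({[(1R,4R)-4-{[tert-butyl(dimethyl)silyl]oxy}-2,6,6-trimethylcyclohex-2-en-1-yl]methyl}sulfonyl)-1-phenyl-1H-tetrazole
Conditions: TBSCl, imidazole, DMF, rt
Reagents that add atoms: tert-butyldimethylsilyl chloride, CC(C)(C)[Si](C)(C)Cl
Why: Standard silylation of the secondary allylic alcohol removes the acidic proton before the carbanion chemistry and leaves a non-leaving group at the allylic position.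

Step 11
Reactants: 15 5-({[(1R,4R)-4-{[tert-butyl(dimethyl)silyl]oxy}-2,6,6-trimethylcyclohex-2-en-1-yl]methyl}sulfonyl)-1-phenyl-1H-tetrazole; 16 crocetin dialdehyde, (2E,4E,6E,8E,10E,12E,14E)-2,6,11,15-tetramethylhexadeca-2,4,6,8,10,12,14-heptaenedial
Product: 17 (2E,4E,6E,8E,10E,12E,14E,16E)-17-[(1R,4R)-4-{[tert-butyl(dimethyl)silyl]oxy}-2,6,6-trimethylcyclohex-2-en-1-yl]-2,6,11,15-tetramethylheptadeca-2,4,6,8,10,12,14,16-octaenal
Conditions: KN(SiMe3)2, THF, −78 °C; anion added to 16 (3 equiv), THF, −78 °C → rt, dark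
Reagents that add atoms: none
Why: In this Julia–Kocienski olefination the C7 sulfonyl carbanion adds to one formyl group of the dialdehyde, which is kept in excess by inverse addition to suppress a second olefination, and Smiles rearrangement with loss of SO2 and the tetrazolate should give mainly the (7E) alkene, as expected for an α-unbranched tetrazolyl sulfone and a conjugated aldehyde, while C6 is not acidic under these conditions.

Step 12
Reactants: 17 (2E,4E,6E,8E,10E,12E,14E,16E)-17-[(1R,4R)-4-{[tert-butyl(dimethyl)silyl]oxy}-2,6,6-trimethylcyclohex-2-en-1-yl]-2,6,11,15-tetramethylheptadeca-2,4,6,8,10,12,14,16-octaenal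
Product: 19 (2E,4E,6E,8E,10E,12E,14E,16E)-17-[(1R,4R)-4-hydroxy-2,6,6-trimethylcyclohex-2-en-1-yl]-2,6,11,15-tetramethylheptadeca-2,4,6,8,10,12,14,16-octaen-1-ol (target), via hydroxy apocarotenal 18 (not isolated)
Conditions: Bu4NF, AcOH, THF, 0 °C → rt; then MeOH, NaBH4, 0 °C, dark
Reagents that add atoms: none
Why: Buffered fluoride cleaves the silyl ether, and NaBH4 then reduces the conjugated aldehyde by 1,2-addition to the allylic alcohol without touching the polyene or the two stereocentres.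

Compound list
1 | mesityl oxide (4-methylpent-3-en-2-one) | CC(C)=CC(C)=O | starting material
2 | tert-butyl(dimethyl)[(4-methylpenta-1,3-dien-2-yl)oxy]silane | C=C(O[Si](C)(C)C(C)(C)C)C=C(C)C | intermediate
3 | (R)-4-benzyloxazolidin-2-one | O=C1N[C@H](Cc2ccccc2)CO1 | starting material
4 | (E)-but-2-enoyl chloride (crotonyl chloride) | C/C=C/C(Cl)=O | starting material
5 | (R)-4-benzyl-3-[(E)-but-2-enoyl]oxazolidin-2-one | C/C=C/C(=O)N1C(=O)OC[C@H]1Cc1ccccc1 | intermediate
6 | (R)-4-benzyl-3-{[(1S,6R)-4-{[tert-butyl(dimethyl)silyl]oxy}-2,2,6-trimethylcyclohex-3-en-1-yl]carbonyl}oxazolidin-2-one | C[C@@H]1CC(O[Si](C)(C)C(C)(C)C)=CC(C)(C)[C@H]1C(=O)N1C(=O)OC[C@H]1Cc1ccccc1 | intermediate (not isolated)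
7 | (R)-4-benzyl-3-{[(1S,6R)-2,2,6-trimethyl-4-oxocyclohexyl]carbonyl}oxazolidin-2-one | C[C@@H]1CC(=O)CC(C)(C)[C@H]1C(=O)N1C(=O)OC[C@H]1Cc1ccccc1 | intermediate
8 | (R)-4-benzyl-3-{[(8S,9R)-7,7,9-trimethyl-1,4-dioxaspiro[4.5]decan-8-yl]carbonyl}oxazolidin-2-one | C[C@@H]1CC2(OCCO2)CC(C)(C)[C@H]1C(=O)N1C(=O)OC[C@H]1Cc1ccccc1 | intermediate
9 | [(8S,9R)-7,7,9-trimethyl-1,4-dioxaspiro[4.5]decan-8-yl]methanol | C[C@@H]1CC2(OCCO2)CC(C)(C)[C@H]1CO | intermediate
10 | 5-({[(8S,9R)-7,7,9-trimethyl-1,4-dioxaspiro[4.5]decan-8-yl]methyl}sulfanyl)-1-phenyl-1H-tetrazole | C[C@@H]1CC2(OCCO2)CC(C)(C)[C@H]1CSc1nnnn1-c1ccccc1 | intermediate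
11 | 5-({[(8S,9R)-7,7,9-trimethyl-1,4-dioxaspiro[4.5]decan-8-yl]methyl}sulfonyl)-1-phenyl-1H-tetrazole | C[C@@H]1CC2(OCCO2)CC(C)(C)[C@H]1CS(=O)(=O)c1nnnn1-c1ccccc1 | intermediate (not isolated)
12 | (4S,5R)-3,3,5-trimethyl-4-{[(1-phenyl-1H-tetrazol-5-yl)sulfonyl]methyl}cyclohexan-1-one | C[C@@H]1CC(=O)CC(C)(C)[C@H]1CS(=O)(=O)c1nnnn1-c1ccccc1 | intermediate
13 | (R)-3,5,5-trimethyl-4-{[(1-phenyl-1H-tetrazol-5-yl)sulfonyl]methyl}cyclohex-2-en-1-one | CC1=CC(=O)CC(C)(C)[C@H]1CS(=O)(=O)c1nnnn1-c1ccccc1 | intermediate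
14 | (1R,4R)-3,5,5-trimethyl-4-{[(1-phenyl-1H-tetrazol-5-yl)sulfonyl]methyl}cyclohex-2-en-1-ol | CC1=C[C@H](O)CC(C)(C)[C@H]1CS(=O)(=O)c1nnnn1-c1ccccc1 | intermediate
15 | 5-({[(1R,4R)-4-{[tert-butyl(dimethyl)silyl]oxy}-2,6,6-trimethylcyclohex-2-en-1-yl]methyl}sulfonyl)-1-phenyl-1H-tetrazole | CC1=C[C@H](O[Si](C)(C)C(C)(C)C)CC(C)(C)[C@H]1CS(=O)(=O)c1nnnn1-c1ccccc1 | intermediate
16 | crocetin dialdehyde, (2E,4E,6E,8E,10E,12E,14E)-2,6,11,15-tetramethylhexadeca-2,4,6,8,10,12,14-heptaenedial | O=C/C(C)=C/C=C/C(C)=C/C=C/C=C(C)/C=C/C=C(\C)C=O | starting material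
17 | (2E,4E,6E,8E,10E,12E,14E,16E)-17-[(1R,4R)-4-{[tert-butyl(dimethyl)silyl]oxy}-2,6,6-trimethylcyclohex-2-en-1-yl]-2,6,11,15-tetramethylheptadeca-2,4,6,8,10,12,14,16-octaenal | CC1=C[C@H](O[Si](C)(C)C(C)(C)C)CC(C)(C)[C@H]1/C=C/C(C)=C/C=C/C(C)=C/C=C/C=C(C)/C=C/C=C(\C)C=O | intermediate
18 | (2E,4E,6E,8E,10E,12E,14E,16E)-17-[(1R,4R)-4-hydroxy-2,6,6-trimethylcyclohex-2-en-1-yl]-2,6,11,15-tetramethylheptadeca-2,4,6,8,10,12,14,16-octaenal | CC1=C[C@H](O)CC(C)(C)[C@H]1/C=C/C(C)=C/C=C/C(C)=C/C=C/C=C(C)/C=C/C=C(\C)C=O | intermediate (not isolated)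
19 | (2E,4E,6E,8E,10E,12E,14E,16E)-17-[(1R,4R)-4-hydroxy-2,6,6-trimethylcyclohex-2-en-1-yl]-2,6,11,15-tetramethylheptadeca-2,4,6,8,10,12,14,16-octaen-1-ol, i.e. (3R,6R)-8'-apo-ε-carotene-3,8'-diol | CC1=C[C@H](O)CC(C)(C)[C@H]1/C=C/C(C)=C/C=C/C(C)=C/C=C/C=C(C)/C=C/C=C(\C)CO | target

Total step count: 12.
Longest linear sequence: 11 steps (step 1 or step 2, then steps 3 to 12).

Steps most likely to fail

Step 3. The annulation may stop after the first C–C bond if the silyl group migrates to the enolate, or closure at the gem-dimethyl terminus may be slow and lose face control at C6. Fallback, from 1 back to 15: the annulation is replaced by the classical condensation of 1 with ethyl acetoacetate (BF3·OEt2, heat; conjugate addition, aldol closure, dehydration). This gives racemic ethyl 2,6,6-trimethyl-4-oxocyclohex-2-ene-1-carboxylate F1, with the C3 ketone and the C4=C5 alkene already in place. Reduction with the (S)-oxazaborolidine and BH3·SMe2 should turn the two enantiomers into diastereomers that are separated by chromatography. The trans ester ethyl (1R,4R)-4-hydroxy-2,6,6-trimethylcyclohex-2-ene-1-carboxylate F2 is kept and the cis ester ethyl (1S,4R)-4-hydroxy-2,6,6-trimethylcyclohex-2-ene-1-carboxylate F3 is set aside. Silylation (TBSCl, imidazole) gives ethyl (1R,4R)-4-{[tert-butyl(dimethyl)silyl]oxy}-2,6,6-trimethylcyclohex-2-ene-1-carboxylate F4. Reduction with i-Bu2AlH (CH2Cl2, −78 °C) gives [(1R,4R)-4-{[tert-butyl(dimethyl)silyl]oxy}-2,6,6-trimethylcyclohex-2-en-1-yl]methanol F5. The Mitsunobu reaction with 1-phenyl-1H-tetrazole-5-thiol gives 5-({[(1R,4R)-4-{[tert-butyl(dimethyl)silyl]oxy}-2,6,6-trimethylcyclohex-2-en-1-yl]methyl}sulfanyl)-1-phenyl-1H-tetrazole F6, and (NH4)6Mo7O24/H2O2 oxidises F6 to 15.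

Step 9. Hydride may be delivered to the wrong face of the C3 carbonyl if the bias of the ring opposes the catalyst, giving the cis alcohol. Fallback, from 13 back to 14: Luche reduction (NaBH4, CeCl3·7H2O, MeOH, −78 °C) gives both C3 epimers, 14 and (1S,4R)-3,5,5-trimethyl-4-{[(1-phenyl-1H-tetrazol-5-yl)sulfonyl]methyl}cyclohex-2-en-1-ol F7, which are separated. F7 is inverted by a Mitsunobu reaction with benzoic acid (PPh3, DIAD) to (1R,4R)-3,5,5-trimethyl-4-{[(1-phenyl-1H-tetrazol-5-yl)sulfonyl]methyl}cyclohex-2-en-1-yl benzoate F8. Cleavage of the benzoate with i-Bu2AlH (CH2Cl2, −78 °C) gives 14, so all material converges on the (3R) alcohol.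

Step 11. The remaining formyl group may undergo a second olefination, and E control at C7=C8 may be incomplete. Fallback, from 16 back to 19: the dialdehyde is differentiated before the coupling. Substoichiometric NaBH4 (THF/MeOH, −20 °C) gives (2E,4E,6E,8E,10E,12E,14E)-16-hydroxy-2,6,11,15-tetramethylhexadeca-2,4,6,8,10,12,14-heptaenal F9, with unreacted 16 recovered. TBSCl/imidazole gives (2E,4E,6E,8E,10E,12E,14E)-16-{[tert-butyl(dimethyl)silyl]oxy}-2,6,11,15-tetramethylhexadeca-2,4,6,8,10,12,14-heptaenal F10. The potassium anion of 15 (KN(SiMe3)2, THF, −78 °C) is combined with one equivalent of F10 to give the bis-silyl ether tert-butyl({(2E,4E,6E,8E,10E,12E,14E,16E)-17-[(1R,4R)-4-{[tert-butyl(dimethyl)silyl]oxy}-2,6,6-trimethylcyclohex-2-en-1-yl]-2,6,11,15-tetramethylheptadeca-2,4,6,8,10,12,14,16-octaen-1-yl}oxy)dimethylsilane F11. A trace of I2 in CH2Cl2 under daylight equilibrates any (7Z) isomer to the all-E polyene, and Bu4NF (THF) removes both silyl groups to give 19.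

Further compounds
F1 | step 3 | ethyl 2,6,6-trimethyl-4-oxocyclohex-2-ene-1-carboxylate (racemic) | CCOC(=O)C1C(C)=CC(=O)CC1(C)C
F2 | step 3 | ethyl (1R,4R)-4-hydroxy-2,6,6-trimethylcyclohex-2-ene-1-carboxylate | CC1=C[C@H](O)CC(C)(C)[C@H]1C(=O)OCC
F3 | step 3 | ethyl (1S,4R)-4-hydroxy-2,6,6-trimethylcyclohex-2-ene-1-carboxylate | CC1=C[C@H](O)CC(C)(C)[C@@H]1C(=O)OCC
F4 | step 3 | ethyl (1R,4R)-4-{[tert-butyl(dimethyl)silyl]oxy}-2,6,6-trimethylcyclohex-2-ene-1-carboxylate | CC1=C[C@H](O[Si](C)(C)C(C)(C)C)CC(C)(C)[C@H]1C(=O)OCC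
F5 | step 3 | [(1R,4R)-4-{[tert-butyl(dimethyl)silyl]oxy}-2,6,6-trimethylcyclohex-2-en-1-yl]methanol | CC1=C[C@H](O[Si](C)(C)C(C)(C)C)CC(C)(C)[C@H]1CO
F6 | step 3 | 5-({[(1R,4R)-4-{[tert-butyl(dimethyl)silyl]oxy}-2,6,6-trimethylcyclohex-2-en-1-yl]methyl}sulfanyl)-1-phenyl-1H-tetrazole | CC1=C[C@H](O[Si](C)(C)C(C)(C)C)CC(C)(C)[C@H]1CSc1nnnn1-c1ccccc1
F7 | step 9 | (1S,4R)-3,5,5-trimethyl-4-{[(1-phenyl-1H-tetrazol-5-yl)sulfonyl]methyl}cyclohex-2-en-1-ol | CC1=C[C@@H](O)CC(C)(C)[C@H]1CS(=O)(=O)c1nnnn1-c1ccccc1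
F8 | step 9 | (1R,4R)-3,5,5-trimethyl-4-{[(1-phenyl-1H-tetrazol-5-yl)sulfonyl]methyl}cyclohex-2-en-1-yl benzoate | CC1=C[C@H](OC(=O)c2ccccc2)CC(C)(C)[C@H]1CS(=O)(=O)c1nnnn1-c1ccccc1
F9 | step 11 | (2E,4E,6E,8E,10E,12E,14E)-16-hydroxy-2,6,11,15-tetramethylhexadeca-2,4,6,8,10,12,14-heptaenal | O=C/C(C)=C/C=C/C(C)=C/C=C/C=C(C)/C=C/C=C(\C)CO
F10 | step 11 | (2E,4E,6E,8E,10E,12E,14E)-16-{[tert-butyl(dimethyl)silyl]oxy}-2,6,11,15-tetramethylhexadeca-2,4,6,8,10,12,14-heptaenal | O=C/C(C)=C/C=C/C(C)=C/C=C/C=C(C)/C=C/C=C(\C)CO[Si](C)(C)C(C)(C)C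
F11 | step 11 | tert-butyl({(2E,4E,6E,8E,10E,12E,14E,16E)-17-[(1R,4R)-4-{[tert-butyl(dimethyl)silyl]oxy}-2,6,6-trimethylcyclohex-2-en-1-yl]-2,6,11,15-tetramethylheptadeca-2,4,6,8,10,12,14,16-octaen-1-yl}oxy)dimethylsilane | CC1=C[C@H](O[Si](C)(C)C(C)(C)C)CC(C)(C)[C@H]1/C=C/C(C)=C/C=C/C(C)=C/C=C/C=C(C)/C=C/C=C(\C)CO[Si](C)(C)C(C)(C)C
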